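Ring A (C1–C2–C3–C4–C5–C10; C4 bears the exocyclic methylene, quaternary C10 the angular methyl) is the last ring to be closed, through the C2–C3 bond. C4=CH2 is treated as a masked ketone, which makes C3 an enol carbon, while C2 is the terminus of a vinyl group on C10. A palladium-catalysed 6-endo hydroalkylation joins the two in one redox-neutral operation and delivers the trans-decalin-4,8-dione. Its precursor is a monocyclic 4-acetyl-3-vinylcyclohexanone (ring B) that already carries the vicinal quaternary centres C9 and C10. It is unravelled from (+)-verbenone, whose cyclobutane controls both centres and then becomes the acetyl group on C5.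

Key step: step 7

Remark on the chemistry: drimane-type numbering is used throughout (ring A = C1–C5, C10; ring B = C5–C10; C8 = CH–CH3, C9 = quaternary carbon with CH3 and the benzylic C11); β is the face of the C10 methyl group; Ar = 2,3,5,6-tetramethoxyphenyl.

Step 1
Reactants: 1 1,2,4,5-tetramethoxybenzene
Product: 3 (2,3,5,6-tetramethoxyphenyl)methanol, via aryllithium 2 (not isolated)
Conditions: n-BuLi, THF, 0 °C → rt; then (CH2O)n, 0 °C → rt; H2O
Reagents that add atoms: formaldehyde (as paraformaldehyde), C=O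
Why: Directed ortho-lithiation removes the ring hydrogen flanked by two methoxy groups and the aryllithium adds to formaldehyde (hydroxymethylation); no stereocentre is involved.

Step 2
Reactants: 3 (2,3,5,6-tetramethoxyphenyl)methanol
Product: 4 3-(bromomethyl)-1,2,4,5-tetramethoxybenzene (2,3,5,6-tetramethoxybenzyl bromide)
Conditions: PBr3, Et2O, 0 °C
Reagents that add atoms: phosphorus tribromide, BrP(Br)Br
Why: Bromination of a benzylic alcohol with PBr3 (SN2 displacement of the intermediate phosphite ester); no stereocentre is involved.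

Step 3
Reactants: 5 (1R,5R)-4,6,6-trimethylbicyclo[3.1.1]hept-3-en-2-one, (+)-verbenone
Product: 7 3,4,6,6-tetramethyl-4-vinylbicyclo[3.1.1]heptan-2-one (vinyl and 3-methyl anti to the CMe2 bridge), via magnesium enolate 6 (not isolated)
Conditions: CH2=CHMgBr, CuBr·SMe2 (20 mol %), THF, −40 °C; then MeI, DMPU, −40 °C → rt
Reagents that add atoms: vinylmagnesium bromide, C=C[Mg]Br; iodomethane, CI
Why: Copper-catalysed conjugate addition of the vinyl Grignard reagent followed by enolate alkylation (tandem 1,4-addition–alkylation): the vinyl group enters from the face opposite the gem-dimethyl bridge, which sets C10 with its methyl syn and its vinyl anti to the bridge, while the configuration of the methylated carbon is erased again in step 4.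

Step 4
Reactants: 7 3,4,6,6-tetramethyl-4-vinylbicyclo[3.1.1]heptan-2-one; 4 2,3,5,6-tetramethoxybenzyl bromide
Product: 9 3,4,6,6-tetramethyl-3-(2,3,5,6-tetramethoxybenzyl)-4-vinylbicyclo[3.1.1]heptan-2-one (benzyl and vinyl anti to the CMe2 bridge; both methyls syn), via lithium enolate 8 (not isolated)
Conditions: LiN(iPr)2, THF, −78 → 0 °C; then 4, DMPU, −78 °C → rt
Reagents that add atoms: none
Why: Enolate C-alkylation: the ketone can enolise only towards C9 because the other α-carbon is a cyclobutane bridgehead, and the benzylic bromide attacks the enolate face opposite the gem-dimethyl bridge, so the arylmethyl group ends cis to the vinyl group and the C9 methyl syn to the bridge (quaternary C9).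

Step 5
Reactants: 9 3,4,6,6-tetramethyl-3-(2,3,5,6-tetramethoxybenzyl)-4-vinylbicyclo[3.1.1]heptan-2-one
Product: 11 4-isopropenyl-2,3-dimethyl-2-(2,3,5,6-tetramethoxybenzyl)-3-vinylcyclohexan-1-one (C8 ketone; 9β-Me; 9α-CH2Ar; 10β-Me; 10α-vinyl; 5β-isopropenyl), via enol acetate 10 (not isolated)
Conditions: Zn(OAc)2, BF3·OEt2, Ac2O, CH2Cl2, 0 °C → rt; then K2CO3, MeOH, rt
Reagents that add atoms: none
Why: Lewis acid-promoted fragmentation of the cyclobutyl ketone (acid-mediated ring opening of a pinan-2-one): the strained C7–C4 bond next to the activated carbonyl breaks, the enol is trapped as its acetate, and the tertiary cation loses a methyl proton to give the isopropenyl group on C5, whose configuration is untouched; methanolysis then frees the C8 ketone.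

Step 6
Reactants: 11 4-isopropenyl-2,3-dimethyl-2-(2,3,5,6-tetramethoxybenzyl)-3-vinylcyclohexan-1-one
Product: 13 4-acetyl-2,3-dimethyl-2-(2,3,5,6-tetramethoxybenzyl)-3-vinylcyclohexan-1-one, via epoxide 12 (not isolated)
Conditions: m-CPBA (1.05 equiv), NaHCO3, CH2Cl2, 0 °C; then H5IO6, THF/H2O, rt
Reagents that add atoms: water, O
Why: Prilezhaev epoxidation selects the electron-richer 1,1-disubstituted isopropenyl alkene over the monosubstituted neopentylic vinyl group, and periodic acid then opens the epoxide with water at its tertiary carbon and cleaves the glycol (oxidative glycol cleavage) to the C4 methyl ketone with loss of formaldehyde; no ring stereocentre is touched and the epoxide epimers converge.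

Step 7
Reactants: 13 4-acetyl-2,3-dimethyl-2-(2,3,5,6-tetramethoxybenzyl)-3-vinylcyclohexan-1-one
Product: 14 9β,10β-dimethyl-9α-(2,3,5,6-tetramethoxybenzyl)-5α-H-trans-decalin-4,8-dione
Conditions: PdCl2(MeCN)2 (10 mol %), CuCl2 (30 mol %), HCl (10 mol %), 1,4-dioxane, 70 °C, sealed tube
Reagents that add atoms: none
Why: Divalent palladium binds the vinyl group and the enol of the methyl ketone attacks its terminal carbon C2 through C3 from the face opposite the metal; the resulting C1–palladium alkyl walks by β-hydride elimination and re-addition via C2 to C3, where it is a palladium enolate that is protonated, so the metal stays divalent and the step is a net cycloisomerisation. The closest known reaction type is the palladium-catalysed intramolecular hydroalkylation of unactivated alkenes by 3-butenyl ketones. Ring A is closed in the 6-endo-trig mode. No new stereocentre arises at C2 or C3; C5 keeps the configuration inherited from the verbenone bridgehead, and because it is now α to the C4 carbonyl the acid present would in any case equilibrate it to the trans-fused decalone, the more stable epimer. The step needs 6-endo over 5-exo closure and C3 over C7 as the nucleophile: attack at C1 is blocked because C1 is neopentylic to quaternary C10, the vinyl group cannot isomerise because C10 carries no hydrogen, the trans-diequatorial acetyl and vinyl groups on C5 and C10 are held within bonding distance, and the C7 enol of the C8 ketone could reach C2 only through a boat of ring B.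

Step 8
Reactants: 14 9β,10β-dimethyl-9α-(2,3,5,6-tetramethoxybenzyl)-5α-H-trans-decalin-4,8-dione
Product: 15 4,4-(ethylenedioxy)-9β,10β-dimethyl-9α-(2,3,5,6-tetramethoxybenzyl)-5α-H-trans-decalin-8-one
Conditions: HOCH2CH2OH, p-TsOH (cat.), benzene, reflux, Dean–Stark
Reagents that add atoms: ethylene glycol, OCCO
Why: Acid-catalysed ketalisation discriminates the C4 ketone from the C8 ketone, which is neopentylic to quaternary C9; C5 is α to C4 but the trans ring fusion is the stable arrangement.

Step 9
Reactants: 15 4,4-(ethylenedioxy)-9β,10β-dimethyl-9α-(2,3,5,6-tetramethoxybenzyl)-5α-H-trans-decalin-8-one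
Product: 16 4,4-(ethylenedioxy)-9β,10β-dimethyl-8-methylene-9α-(2,3,5,6-tetramethoxybenzyl)-5α-H-trans-decalin
Conditions: Ph3PCH3Br, KOtBu, toluene, 90 °C
Reagents that add atoms: methyltriphenylphosphonium bromide, C[P+](c1ccccc1)(c1ccccc1)c1ccccc1.[Br-]
Why: Wittig methylenation of the hindered C8 ketone with the small unstabilised ylide at elevated temperature while the ketal shields C4; no stereocentre is formed.

Step 10
Reactants: 16 4,4-(ethylenedioxy)-9β,10β-dimethyl-8-methylene-9α-(2,3,5,6-tetramethoxybenzyl)-5α-H-trans-decalin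
Product: 17 4,4-(ethylenedioxy)-8β,9β,10β-trimethyl-9α-(2,3,5,6-tetramethoxybenzyl)-5α-H-trans-decalin
Conditions: H2 (1 atm), PtO2, EtOAc, rt
Reagents that add atoms: none
Why: Heterogeneous hydrogenation of the exocyclic alkene should deliver hydrogen to the α-face of C8, because the β-face is screened by the syn-axial C10 methyl and the C9 methyl and the α-oriented arylmethyl group can anchor the substrate to the catalyst surface, which sets the axial 8β-methyl stereocentre.

Step 11
Reactants: 17 4,4-(ethylenedioxy)-8β,9β,10β-trimethyl-9α-(2,3,5,6-tetramethoxybenzyl)-5α-H-trans-decalin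
Product: 18 8β,9β,10β-trimethyl-9α-(2,3,5,6-tetramethoxybenzyl)-5α-H-trans-decalin-4-one
Conditions: 1 M HCl, THF, rt
Reagents that add atoms: water, O
Why: Acid hydrolysis of the dioxolane regenerates the C4 ketone without touching the aryl methyl ethers, and C5 remains in the stable trans-fused configuration.

Step 12
Reactants: 18 8β,9β,10β-trimethyl-9α-(2,3,5,6-tetramethoxybenzyl)-5α-H-trans-decalin-4-one
Product: 19 8β,9β,10β-trimethyl-4-methylene-9α-(2,3,5,6-tetramethoxybenzyl)-5α-H-trans-decalin
Conditions: Ph3PCH3Br, KOtBu, THF, 0 °C → rt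
Reagents that add atoms: methyltriphenylphosphonium bromide, C[P+](c1ccccc1)(c1ccccc1)c1ccccc1.[Br-]
Why: Wittig methylenation installs the exocyclic C4 methylene; the basic ylide may enolise the ketone towards C5 but the trans-fused ketone is the thermodynamic epimer, so C5 is not scrambled.

Step 13
Reactants: 19 8β,9β,10β-trimethyl-4-methylene-9α-(2,3,5,6-tetramethoxybenzyl)-5α-H-trans-decalin
Product: 20 2,5-dimethoxy-3-[(8β,9β,10β-trimethyl-4-methylene-5α-H-trans-decalin-9α-yl)methyl]-1,4-benzoquinone
Conditions: (NH4)2Ce(NO3)6, MeCN/H2O, 0 °C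
Reagents that add atoms: water, O
Why: Oxidative demethylation of a para-dimethoxy pair by tetravalent cerium gives the 1,4-benzoquinone (both para pairs of the symmetric arene lead to the same quinone), and the isolated exocyclic alkene is inert to the one-electron oxidant.

Step 14
Reactants: 20 2,5-dimethoxy-3-[(8β,9β,10β-trimethyl-4-methylene-5α-H-trans-decalin-9α-yl)methyl]-1,4-benzoquinone
Product: 21 2-hydroxy-5-methoxy-3-[(8β,9β,10β-trimethyl-4-methylene-5α-H-trans-decalin-9α-yl)methyl]-1,4-benzoquinone (CNP0109104.1)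
Conditions: KOH, MeOH/H2O, rt; then 1 M HCl
Reagents that add atoms: potassium hydroxide, [K+].[OH-]
Why: Addition–elimination hydrolysis of a vinylogous ester: the methoxy group next to the side chain is twisted out of conjugation by its two flanking substituents and should be exchanged first, and the resulting vinylogous acid anion deactivates the quinone against a second exchange.

Compound list
1 | 1,2,4,5-tetramethoxybenzene | COc1cc(OC)c(OC)cc1OC | starting material
2 | (2,3,5,6-tetramethoxyphenyl)lithium | [Li]c1c(OC)c(OC)cc(OC)c1OC | intermediate (not isolated)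
3 | (2,3,5,6-tetramethoxyphenyl)methanol | OCc1c(OC)c(OC)cc(OC)c1OC | intermediate
4 | 3-(bromomethyl)-1,2,4,5-tetramethoxybenzene | BrCc1c(OC)c(OC)cc(OC)c1OC | intermediate
5 | (1R,5R)-4,6,6-trimethylbicyclo[3.1.1]hept-3-en-2-one, (+)-verbenone | O=C1C=C(C)[C@H]2C[C@@H]1C2(C)C | starting material
6 | bromomagnesium enolate of 4,6,6-trimethyl-4-vinylbicyclo[3.1.1]heptan-2-one (vinyl anti to the CMe2 bridge) | Br[Mg]OC1=C[C@@](C)(C=C)[C@H]2C[C@@H]1C2(C)C | intermediate (not isolated)
7 | 3,4,6,6-tetramethyl-4-vinylbicyclo[3.1.1]heptan-2-one (vinyl and 3-methyl anti to the CMe2 bridge) | O=C1[C@@H](C)[C@@](C)(C=C)[C@H]2C[C@@H]1C2(C)C | intermediate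
8 | lithium enolate of 7 | [Li]OC1=C(C)[C@@](C)(C=C)[C@H]2C[C@@H]1C2(C)C | intermediate (not isolated)
9 | 3,4,6,6-tetramethyl-3-(2,3,5,6-tetramethoxybenzyl)-4-vinylbicyclo[3.1.1]heptan-2-one (benzyl and vinyl anti to the CMe2 bridge, both methyls syn) | O=C1[C@@](C)(Cc3c(OC)c(OC)cc(OC)c3OC)[C@@](C)(C=C)[C@H]2C[C@@H]1C2(C)C | intermediate
10 | 4-isopropenyl-5,6-dimethyl-6-(2,3,5,6-tetramethoxybenzyl)-5-vinylcyclohex-1-en-1-yl acetate | CC(=O)OC1=CC[C@@H](C(C)=C)[C@](C)(C=C)[C@]1(C)Cc2c(OC)c(OC)cc(OC)c2OC | intermediate (not isolated)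
11 | 4-isopropenyl-2,3-dimethyl-2-(2,3,5,6-tetramethoxybenzyl)-3-vinylcyclohexan-1-one (2-methyl, 3-methyl and isopropenyl on the β-face; benzyl and vinyl on the α-face) | O=C1CC[C@@H](C(C)=C)[C@](C)(C=C)[C@]1(C)Cc2c(OC)c(OC)cc(OC)c2OC | intermediate
12 | 2,3-dimethyl-4-(2-methyloxiran-2-yl)-2-(2,3,5,6-tetramethoxybenzyl)-3-vinylcyclohexan-1-one (both epimers at the oxirane carbon) | O=C1CC[C@@H](C2(C)CO2)[C@](C)(C=C)[C@]1(C)Cc2c(OC)c(OC)cc(OC)c2OC | intermediate (not isolated)
13 | 4-acetyl-2,3-dimethyl-2-(2,3,5,6-tetramethoxybenzyl)-3-vinylcyclohexan-1-one | O=C1CC[C@@H](C(C)=O)[C@](C)(C=C)[C@]1(C)Cc2c(OC)c(OC)cc(OC)c2OC | intermediate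
14 | 9β,10β-dimethyl-9α-(2,3,5,6-tetramethoxybenzyl)-5α-H-trans-decalin-4,8-dione | O=C1CCC[C@@]2(C)[C@H]1CCC(=O)[C@@]2(C)Cc3c(OC)c(OC)cc(OC)c3OC | intermediate
15 | 4,4-(ethylenedioxy)-9β,10β-dimethyl-9α-(2,3,5,6-tetramethoxybenzyl)-5α-H-trans-decalin-8-one | O1CCOC12CCC[C@@]3(C)[C@H]2CCC(=O)[C@@]3(C)Cc2c(OC)c(OC)cc(OC)c2OC | intermediate
16 | 4,4-(ethylenedioxy)-9β,10β-dimethyl-8-methylene-9α-(2,3,5,6-tetramethoxybenzyl)-5α-H-trans-decalin | O1CCOC12CCC[C@@]3(C)[C@H]2CCC(=C)[C@@]3(C)Cc2c(OC)c(OC)cc(OC)c2OC | intermediate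
17 | 4,4-(ethylenedioxy)-8β,9β,10β-trimethyl-9α-(2,3,5,6-tetramethoxybenzyl)-5α-H-trans-decalin | O1CCOC12CCC[C@@]3(C)[C@H]2CC[C@H](C)[C@@]3(C)Cc2c(OC)c(OC)cc(OC)c2OC | intermediate
18 | 8β,9β,10β-trimethyl-9α-(2,3,5,6-tetramethoxybenzyl)-5α-H-trans-decalin-4-one | O=C1CCC[C@@]2(C)[C@H]1CC[C@H](C)[C@@]2(C)Cc3c(OC)c(OC)cc(OC)c3OC | intermediate
19 | 8β,9β,10β-trimethyl-4-methylene-9α-(2,3,5,6-tetramethoxybenzyl)-5α-H-trans-decalin | C=C1CCC[C@@]2(C)[C@H]1CC[C@H](C)[C@@]2(C)Cc3c(OC)c(OC)cc(OC)c3OC | intermediate
20 | 2,5-dimethoxy-3-[(8β,9β,10β-trimethyl-4-methylene-5α-H-trans-decalin-9α-yl)methyl]-1,4-benzoquinone | C=C1CCC[C@@]2(C)[C@H]1CC[C@H](C)[C@@]2(C)CC3=C(OC)C(=O)C=C(OC)C3=O | intermediate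
21 | 2-hydroxy-5-methoxy-3-[(8β,9β,10β-trimethyl-4-methylene-5α-H-trans-decalin-9α-yl)methyl]-1,4-benzoquinone (CNP0109104.1) | C=C1CCC[C@@]2(C)[C@H]1CC[C@H](C)[C@@]2(C)CC1=C(O)C(=O)C=C(OC)C1=O | target

Total step count: 14
Longest linear sequence: 13 steps (steps 1, 2 and 4–14, from 1,2,4,5-tetramethoxybenzene 1 through benzylic bromide 4 to 21).

Steps most likely to fail

Step 7 (key step). The methyl ketone is only weakly enolised, so carbopalladation of the vinyl group may be too slow. Oxidation of the electron-rich arene by the copper and palladium salts, or acid-induced aldol chemistry of the 1,5-diketone, could then consume the material. The fallback replaces the cycloisomerisation by a polar alkylation that forms the same C2–C3 bond. Setting out from 13, the vinyl group is hydroborated with 9-borabicyclo[3.3.1]nonane (THF, 0 °C) and oxidised with NaBO3 to the primary alcohol 4-acetyl-3-(2-hydroxyethyl)-2,3-dimethyl-2-(2,3,5,6-tetramethoxybenzyl)cyclohexan-1-one F1. I2, PPh3 and imidazole convert it into the primary iodide 4-acetyl-3-(2-iodoethyl)-2,3-dimethyl-2-(2,3,5,6-tetramethoxybenzyl)cyclohexan-1-one F2. KOtBu in THF then closes ring A by intramolecular C-alkylation of the methyl ketone enolate at C3 (6-exo-tet), and the route is rejoined at 14.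

Step 10. Facial selectivity may be poor or reversed: the axial arylmethyl group on C9 hinders the α-face, so hydrogen may be delivered to the β-face and give the equatorial 8α-methyl epimer. The fallback uses the exposed β-face for oxygen and brings in the hydrogen by an intramolecular shift. Setting out from 16, dimethyldioxirane in acetone should epoxidise the β-face to the spiro-epoxide (8β-O) F3. Methylaluminium bis(4-bromo-2,6-di-tert-butylphenoxide) then induces a Meinwald rearrangement in which hydride migrates to C8 anti to the departing oxygen, giving the 8β-carbaldehyde F4. NaBH4 reduces it to the 8β-hydroxymethyl compound F5, I2, PPh3 and imidazole give the 8β-iodomethyl compound F6, and Bu3SnH with AIBN removes the iodine and rejoins the route at 17.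

Step 4. C-alkylation at the neopentylic enolate carbon, next to quaternary C10 and with a di-ortho-substituted benzylic bromide, may be too slow, so that O-alkylation or decomposition of the bromide dominates. The fallback uses a more compact carbonyl electrophile. Alcohol 3 is oxidised with MnO2 to 2,3,5,6-tetramethoxybenzaldehyde F7. Setting out from 7, the lithium enolate is added to F7 at −78 °C (aldol addition, again from the face opposite the bridge) to give the β-hydroxy ketone 3-[hydroxy(2,3,5,6-tetramethoxyphenyl)methyl]-3,4,6,6-tetramethyl-4-vinylbicyclo[3.1.1]heptan-2-one F8. Ionic deoxygenation of the electron-rich benzylic alcohol with Et3SiH and CF3CO2H at low temperature then rejoins the route at 9.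

Further compounds
F1 | step 7 | 4-acetyl-3-(2-hydroxyethyl)-2,3-dimethyl-2-(2,3,5,6-tetramethoxybenzyl)cyclohexan-1-one | O=C1CC[C@@H](C(C)=O)[C@](C)(CCO)[C@]1(C)Cc2c(OC)c(OC)cc(OC)c2OC
F2 | step 7 | 4-acetyl-3-(2-iodoethyl)-2,3-dimethyl-2-(2,3,5,6-tetramethoxybenzyl)cyclohexan-1-one | O=C1CC[C@@H](C(C)=O)[C@](C)(CCI)[C@]1(C)Cc2c(OC)c(OC)cc(OC)c2OC
F3 | step 10 | spiro-epoxide of 16 at C8 (oxygen on the β-face) | O1CCOC12CCC[C@@]3(C)[C@H]2CC[C@@]4(CO4)[C@@]3(C)Cc2c(OC)c(OC)cc(OC)c2OC
F4 | step 10 | 4,4-(ethylenedioxy)-9β,10β-dimethyl-9α-(2,3,5,6-tetramethoxybenzyl)-5α-H-trans-decalin-8β-carbaldehyde | O1CCOC12CCC[C@@]3(C)[C@H]2CC[C@H](C=O)[C@@]3(C)Cc2c(OC)c(OC)cc(OC)c2OC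
F5 | step 10 | 8β-(hydroxymethyl) analogue of 17 | O1CCOC12CCC[C@@]3(C)[C@H]2CC[C@H](CO)[C@@]3(C)Cc2c(OC)c(OC)cc(OC)c2OC
F6 | step 10 | 8β-(iodomethyl) analogue of 17 | O1CCOC12CCC[C@@]3(C)[C@H]2CC[C@H](CI)[C@@]3(C)Cc2c(OC)c(OC)cc(OC)c2OC
F7 | step 4 | 2,3,5,6-tetramethoxybenzaldehyde | O=Cc1c(OC)c(OC)cc(OC)c1OC
F8 | step 4 | 3-[hydroxy(2,3,5,6-tetramethoxyphenyl)methyl]-3,4,6,6-tetramethyl-4-vinylbicyclo[3.1.1]heptan-2-one | O=C1[C@@](C)(C(O)c3c(OC)c(OC)cc(OC)c3OC)[C@@](C)(C=C)[C@H]2C[C@@H]1C2(C)C
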